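**Retrosynthetic overview**
1. Feature used: ring A is a 1,4-quinone with carbonyls at C1 and C4, the side chain on C2 and only H on C3. It is fused through C4a/C8a to a ring B with identical oxygens at C5 and C8. The C1–C8a–C4a–C4 diacyl unit is therefore symmetric, and C2=C3 with the C1' stereocentre can arrive as a terminal alkyne in either orientation.
2. Last disconnection: the two phenols are masked as MOM ethers, which are removed under cold aprotic conditions once the skeleton is complete.
3. Key disconnection: C1–C2 and C3–C4 of ring A. This leads back to 3,6-bis(methoxymethoxy)benzocyclobutene-1,2-dione, opened at its C(O)–C(O) bond by cobalt, and (R)-6-methylhept-5-en-1-yn-3-yl 2-methylpropanoate.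
4. Dione: aryne/ketene acetal [2+2] on bromohydroquinone dimethyl ether, benzylic dibromination, hydrolysis, methyl-to-MOM exchange. Alkyne ester: prenyl bromide plus propargyl alcohol, E-reduction, Sharpless epoxidation (sets C1'), chloride, base-induced double elimination, acylation.
5. Ring order: ring B is bought, the four-membered ring is built on it in step 1, and that ring is expanded to six-membered ring A in step 12.

Key step: step 12

Remark: the phenol oxygens are carried as methyl ethers through the radical bromination and the strong-acid hydrolysis, which MOM acetals would not survive, and are exchanged for MOM only on the finished dione; ClCo(PPh3)3 is taken as a purchased reagent, and atom numbers follow naphthalene-1,4-dione numbering with C1' as the carbinol carbon.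

**Step 1**
Reactants: 1 2-bromo-1,4-dimethoxybenzene; 2 1,1-diethoxyethene
Product: 5 3,6-dimethoxybenzocyclobuten-1(2H)-one, via 3,6-dimethoxybenzyne 3 (not isolated), via diethyl acetal cycloadduct 4 (not isolated)
Conditions: NaNH2 (2.5 equiv), 2 (2 equiv), THF, reflux; then 1 M aq HCl, THF, rt
Reagents that add atoms: water, O
Why: Aryne [2+2] cycloaddition, in which NaNH2 removes the C3–H flanked by Br and OMe, bromide leaves, the symmetric aryne 3 is trapped by the nucleophilic ketene acetal as a single regioisomer 4, and dilute-acid acetal hydrolysis frees the ketone without touching the aryl methyl ethers.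

**Step 2**
Reactants: 5 3,6-dimethoxybenzocyclobuten-1(2H)-one
Product: 6 2,2-dibromo-3,6-dimethoxybenzocyclobuten-1(2H)-one
Conditions: NBS (2.2 equiv), (BzO)2 (cat.), CCl4 (or PhCF3), reflux
Reagents that add atoms: N-bromosuccinimide, O=C1CCC(=O)N1Br
Why: Wohl–Ziegler radical bromination should occur twice at the only benzylic, α-keto CH2 group, and aryl methyl ethers tolerate it whereas the O–CH2–O hydrogens of MOM ethers would be abstracted.

**Step 3**
Reactants: 6 2,2-dibromo-3,6-dimethoxybenzocyclobuten-1(2H)-one
Product: 7 3,6-dimethoxybenzocyclobutene-1,2-dione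
Conditions: 50% aq H2SO4, 55–60 °C
Reagents that add atoms: water, O
Why: Acid hydrolysis of a geminal dihalide to a carbonyl group, chosen because benzocyclobutenediones are stable in strong acid but are ring-opened by hydroxide.

**Step 4**
Reactants: 7 3,6-dimethoxybenzocyclobutene-1,2-dione
Product: 9 3,6-dihydroxybenzocyclobutene-1,2-dione, via bis(dibromoboryl) ether 8 (not isolated)
Conditions: BBr3 (3 equiv), CH2Cl2, −78 °C to rt; then ice-water
Reagents that add atoms: none
Why: Lewis acid ether cleavage, in which BBr3 binds each methoxy oxygen, bromide removes the methyl group by SN2 to leave aryl borate 8, and water hydrolyses 8, while the acid-stable dione is only reversibly complexed.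

**Step 5**
Reactants: 9 3,6-dihydroxybenzocyclobutene-1,2-dione
Product: 10 3,6-bis(methoxymethoxy)benzocyclobutene-1,2-dione
Conditions: MOMCl (3 equiv), iPr2NEt (4 equiv), CH2Cl2, 0 °C to rt
Reagents that add atoms: chloromethyl methyl ether, COCCl
Why: Williamson-type O-alkylation of the acidic, carbonyl-conjugated phenols by a very reactive α-chloro ether, using a hindered amine base that cannot add to the strained dione.

**Step 6**
Reactants: 11 prenyl bromide (1-bromo-3-methylbut-2-ene); 12 propargyl alcohol
Product: 13 6-methylhept-5-en-2-yn-1-ol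
Conditions: CuI (10 mol %), K2CO3, n-Bu4NBr (cat.), DMF, rt
Reagents that add atoms: none
Why: Copper-catalysed coupling of a terminal alkyne with an allylic halide should form the C–C bond at the unhindered primary carbon of prenyl bromide, and carbonate is too weak a base to cause O-alkylation of the hydroxyl group.

**Step 7**
Reactants: 13 6-methylhept-5-en-2-yn-1-ol
Product: 14 (2E)-6-methylhepta-2,5-dien-1-ol
Conditions: LiAlH4 (1.5 equiv), THF, reflux; aqueous work-up
Reagents that add atoms: none
Why: Hydroxyl-directed trans-hydroalumination of a propargylic alcohol followed by protonolysis gives the E-allylic alcohol, and the isolated trisubstituted alkene is inert to LiAlH4.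

**Step 8**
Reactants: 14 (2E)-6-methylhepta-2,5-dien-1-ol
Product: 15 [(2R,3R)-3-(3-methylbut-2-en-1-yl)oxiran-2-yl]methanol
Conditions: Ti(OiPr)4 (10 mol %), D-(−)-diisopropyl tartrate (12 mol %), t-BuOOH (2 equiv), 4 Å MS, CH2Cl2, −20 °C
Reagents that add atoms: tert-butyl hydroperoxide, CC(C)(C)OO
Why: Sharpless asymmetric epoxidation, in which the titanium tartrate complex binds the allylic hydroxyl so that only C2=C3 reacts and the remote alkene is left, and the D-(−)-tartrate directs oxygen to the face that gives the (2R,3R)-epoxide, whose C3–O bond becomes the C1'–O bond of the target with R configuration.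

**Step 9**
Reactants: 15 [(2R,3R)-3-(3-methylbut-2-en-1-yl)oxiran-2-yl]methanol
Product: 16 (2S,3R)-2-(chloromethyl)-3-(3-methylbut-2-en-1-yl)oxirane
Conditions: PPh3 (1.3 equiv), CCl4, NaHCO3 (solid), reflux
Reagents that add atoms: tetrachloromethane, ClC(Cl)(Cl)Cl
Why: Appel reaction, in which the primary alcohol is activated at phosphorus and displaced by chloride under near-neutral conditions, so neither epoxide carbon is touched and only the C2 descriptor changes because CH2Cl outranks C3.

**Step 10**
Reactants: 16 (2S,3R)-2-(chloromethyl)-3-(3-methylbut-2-en-1-yl)oxirane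
Product: 18 (R)-6-methylhept-5-en-1-yn-3-ol, via lithium chlorovinyl alkoxide 17 (not isolated)
Conditions: LDA (commercial solution, 3.2 equiv), THF, −78 to −30 °C; then H2O
Reagents that add atoms: none
Why: Base-induced double elimination of a 1-chloro-2,3-epoxide, in which LDA removes a proton of the CH2Cl group, the C2–O bond opens to 17, a second loss of HCl gives the alkyne (held deprotonated until the quench), and the C3–O bond is never broken, so the R centre is kept.

**Step 11**
Reactants: 18 (R)-6-methylhept-5-en-1-yn-3-ol
Product: 19 (R)-6-methylhept-5-en-1-yn-3-yl 2-methylpropanoate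
Conditions: isobutyryl chloride (1.3 equiv), Et3N, DMAP (cat.), CH2Cl2, 0 °C
Reagents that add atoms: isobutyryl chloride, CC(C)C(Cl)=O
Why: DMAP-catalysed acylation (nucleophilic catalysis) takes place at oxygen only, so the C–O bond and the R configuration are kept.

**Step 12**
Reactants: 10 3,6-bis(methoxymethoxy)benzocyclobutene-1,2-dione; 19 (R)-6-methylhept-5-en-1-yn-3-yl 2-methylpropanoate
Product: 22 isobutylshikonin 5,8-bis(methoxymethyl) ether, via chloro phthaloylcobalt complex 20 (not isolated), via cationic acetonitrile phthaloylcobalt complex 21 (not isolated)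
Conditions: ClCo(PPh3)3 (1.05 equiv), PhCl, rt, Ar; evaporate; AgBF4 (2 equiv), MeCN, rt, filter off AgCl; then 19 (1.5 equiv), 70 °C
Reagents that add atoms: none
Why: The monovalent cobalt of ClCo(PPh3)3 adds oxidatively across the strained acyl–acyl bond of 10 with loss of one PPh3 to give the five-membered diacyl metallacycle 20 of trivalent cobalt; AgBF4 then replaces chloride by labile MeCN (21), the alkyne of 19 binds and inserts into one acyl–Co bond (C1–C2), and the seven-membered cobaltacycle forms C3–C4 by reductive elimination. The closest known reaction type is the stoichiometric phthaloylcobalt–alkyne naphthoquinone annulation, which accepts terminal and heteroatom-functionalised alkynes. Ring A is closed as a six-membered carbocycle by a metal-templated formal [4+2] union of the C4–C4a–C8a–C1 diacyl unit with C2≡C3, the last bond coming from vinyl–acyl reductive elimination, and it appears directly at the quinone oxidation level. No stereocentre is created, and C1' of 19 keeps all four of its bonds, so the R configuration is carried over. The step needs reaction at the alkyne rather than the trisubstituted alkene, secured by the much better binding and insertion of an unhindered terminal alkyne at the cationic acylcobalt centre, and it needs the propargylic ester to stay in place, which is why chloride is abstracted and AgCl removed before 19 is added while the remaining silver ion is tied up by the released PPh3. The orientation of insertion does not matter, because a mirror plane through cobalt in 20 makes the two acyl–Co bonds equivalent.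

**Step 13**
Reactants: 22 isobutylshikonin 5,8-bis(methoxymethyl) ether
Product: 24 isobutylshikonin (target), via bis(trimethylsilyl) ether 23 (not isolated)
Conditions: Me3SiBr (5 equiv), 4 Å MS, CH2Cl2, −40 to −20 °C; then pH 7 buffer
Reagents that add atoms: none
Why: Silyl halide cleavage of acetals, in which Me3SiBr silylates the MOM oxygens, bromide takes away the CH2OMe groups and the peri-carbonyl aryl silyl ethers of 23 hydrolyse at the buffered quench, under conditions aprotic and cold enough to spare the C1' ester, the trisubstituted alkene and the quinone.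

**Compound list**
1 | 2-bromo-1,4-dimethoxybenzene | COc1ccc(OC)c(Br)c1 | starting material
2 | 1,1-diethoxyethene | C=C(OCC)OCC | starting material
3 | 3,6-dimethoxybenzyne | COC1=CC=C(OC)C#C1 | intermediate
4 | 1,1-diethoxy-3,6-dimethoxy-1,2-dihydrobenzocyclobutene | CCOC1(OCC)Cc2c(OC)ccc(OC)c21 | intermediate
5 | 3,6-dimethoxybenzocyclobuten-1(2H)-one | COc1ccc(OC)c2c1CC2=O | intermediate
6 | 2,2-dibromo-3,6-dimethoxybenzocyclobuten-1(2H)-one | COc1ccc(OC)c2c1C(Br)(Br)C2=O | intermediate
7 | 3,6-dimethoxybenzocyclobutene-1,2-dione | COc1ccc(OC)c2c1C(=O)C2=O | intermediate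
8 | 3,6-bis(dibromoboryloxy)benzocyclobutene-1,2-dione | BrB(Br)Oc1ccc(OB(Br)Br)c2c1C(=O)C2=O | intermediate
9 | 3,6-dihydroxybenzocyclobutene-1,2-dione | Oc1ccc(O)c2c1C(=O)C2=O | intermediate
10 | 3,6-bis(methoxymethoxy)benzocyclobutene-1,2-dione | COCOc1ccc(OCOC)c2c1C(=O)C2=O | intermediate
11 | prenyl bromide | CC(C)=CCBr | starting material
12 | propargyl alcohol | OCC#C | starting material
13 | 6-methylhept-5-en-2-yn-1-ol | CC(C)=CCC#CCO | intermediate
14 | (2E)-6-methylhepta-2,5-dien-1-ol | CC(C)=CC/C=C/CO | intermediate
15 | [(2R,3R)-3-(3-methylbut-2-en-1-yl)oxiran-2-yl]methanol | OC[C@H]1O[C@@H]1CC=C(C)C | intermediate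
16 | (2S,3R)-2-(chloromethyl)-3-(3-methylbut-2-en-1-yl)oxirane | ClC[C@H]1O[C@@H]1CC=C(C)C | intermediate
17 | lithium (3R)-1-chloro-6-methylhepta-1,5-dien-3-olate (alkene geometry at C1=C2 not defined) | CC(C)=CC[C@@H]([O-])C=CCl.[Li+] | intermediate
18 | (R)-6-methylhept-5-en-1-yn-3-ol | CC(C)=CC[C@@H](O)C#C | intermediate
19 | (R)-6-methylhept-5-en-1-yn-3-yl 2-methylpropanoate | CC(C)=CC[C@@H](OC(=O)C(C)C)C#C | intermediate
20 | chlorobis(triphenylphosphine)[3,6-bis(methoxymethoxy)phthaloyl]cobalt | COCOc1ccc(OCOC)c2c1C(=O)[Co-2](Cl)([P+](c1ccccc1)(c1ccccc1)c1ccccc1)([P+](c1ccccc1)(c1ccccc1)c1ccccc1)C2=O | intermediate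
21 | bis(acetonitrile)bis(triphenylphosphine)[3,6-bis(methoxymethoxy)phthaloyl]cobalt tetrafluoroborate | COCOc1ccc(OCOC)c2c1C(=O)[Co-3]([N+]#CC)([N+]#CC)([P+](c1ccccc1)(c1ccccc1)c1ccccc1)([P+](c1ccccc1)(c1ccccc1)c1ccccc1)C2=O.F[B-](F)(F)F | intermediate
22 | isobutylshikonin 5,8-bis(methoxymethyl) ether, (1R)-1-[5,8-bis(methoxymethoxy)-1,4-dioxonaphthalen-2-yl]-4-methylpent-3-en-1-yl 2-methylpropanoate | CC(C)=CC[C@@H](OC(=O)C(C)C)C1=CC(=O)c2c(OCOC)ccc(OCOC)c2C1=O | intermediate
23 | isobutylshikonin 5,8-bis(trimethylsilyl) ether | CC(C)=CC[C@@H](OC(=O)C(C)C)C1=CC(=O)c2c(O[Si](C)(C)C)ccc(O[Si](C)(C)C)c2C1=O | intermediate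
24 | isobutylshikonin, (1R)-1-(5,8-dihydroxy-1,4-dioxonaphthalen-2-yl)-4-methylpent-3-en-1-yl 2-methylpropanoate | CC(C)=CC[C@@H](OC(=O)C(C)C)C1=CC(=O)c2c(O)ccc(O)c2C1=O | target

**Total step count:** 13. **Longest linear sequence:** 8 (steps 6–13). The dione branch, steps 1–5, joins at step 12.

**Steps most likely to fail**

**Step 12.**
- Residual silver ion or the cationic cobalt centre may trigger migration or ionisation of the propargylic acyloxy group.
- The terminal alkyne may be metalated or oligomerised.
- The phosphine released at the end may add in conjugate fashion to the free C3 position of the new quinone.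
- The fallback changes the reacting metal species to one that needs neither silver nor phosphine. It sets out from 10.
- After the insertion to 20, both phosphines are displaced with dimethylglyoxime in pyridine at rt. This gives the neutral octahedral complex chloro(dimethylglyoxime)(pyridine)[3,6-bis(methoxymethoxy)phthaloyl]cobalt F1, which is isolated and washed free of PPh3.
- Heating F1 with 19 and CoCl2·6H2O as a mild Lewis acid in ClCH2CH2Cl at 70–80 °C is a known variant of the annulation that suits terminal alkynes. It comes back to the route at 22.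

**Step 13.**
- The C1' acyloxy group may ionise under acid assistance, helped by the electron-rich tautomer of the liberated naphthazarin.
- Adventitious HBr may add to the prenyl alkene or the quinone.
- The cleavage may stop after one MOM group.
- The fallback replaces acid-labile protection by fluoride-labile protection and sets out from 9.
- Silylation with TBSOTf and 2,6-lutidine in CH2Cl2 at 0 °C gives 3,6-bis(tert-butyldimethylsilyloxy)benzocyclobutene-1,2-dione F2.
- The cobalt sequence of step 12 with 19 then runs through the chloro phthaloylcobalt complex F3 and the cationic acetonitrile complex F4 to isobutylshikonin 5,8-bis(tert-butyldimethylsilyl) ether F5.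
- Et3N·3HF (or n-Bu4NF buffered with AcOH) in THF at 0 °C removes both aryl silyl groups, and the route is rejoined at 24.

**Step 10.**
- Deprotonation at the allylic C4–H2 next to the epoxide may compete with deprotonation of CH2Cl, so that the C3–O bond opens towards a conjugated diene and the stereocentre is lost.
- The fallback sets the stereocentre by reagent-controlled ketone reduction instead and sets out from 15.
- H5IO6 (2.2 equiv) in THF–Et2O–H2O at 0 °C opens and cleaves the epoxy alcohol to 4-methylpent-3-enal F6.
- HC≡CMgBr in THF at −78 to 0 °C gives racemic 6-methylhept-5-en-1-yn-3-ol F7.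
- Dess–Martin periodinane in CH2Cl2 gives 6-methylhept-5-en-1-yn-3-one F8 under neutral conditions that should not move the alkene into conjugation.
- Midland reduction with (R)-Alpine-Borane (B-isopinocampheyl-9-borabicyclo[3.3.1]nonane from (+)-α-pinene), neat or in THF at rt, should deliver hydride to the face that gives the R alcohol, because the slim ethynyl group takes the hindered position in the cyclic transition state. The route is rejoined at 18.

**Further compounds**
F1 | step 12 | chloro(dimethylglyoxime)(pyridine)[3,6-bis(methoxymethoxy)phthaloyl]cobalt | COCOc1ccc(OCOC)c2c1C(=O)[Co-3]3(Cl)([n+]4ccccc4)([N+](O)=C(C)C(C)=[N+]3O)C2=O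
F2 | step 13 | 3,6-bis(tert-butyldimethylsilyloxy)benzocyclobutene-1,2-dione | CC(C)(C)[Si](C)(C)Oc1ccc(O[Si](C)(C)C(C)(C)C)c2c1C(=O)C2=O
F3 | step 13 | chlorobis(triphenylphosphine)[3,6-bis(tert-butyldimethylsilyloxy)phthaloyl]cobalt | CC(C)(C)[Si](C)(C)Oc1ccc(O[Si](C)(C)C(C)(C)C)c2c1C(=O)[Co-2](Cl)([P+](c1ccccc1)(c1ccccc1)c1ccccc1)([P+](c1ccccc1)(c1ccccc1)c1ccccc1)C2=O
F4 | step 13 | bis(acetonitrile)bis(triphenylphosphine)[3,6-bis(tert-butyldimethylsilyloxy)phthaloyl]cobalt tetrafluoroborate | CC(C)(C)[Si](C)(C)Oc1ccc(O[Si](C)(C)C(C)(C)C)c2c1C(=O)[Co-3]([N+]#CC)([N+]#CC)([P+](c1ccccc1)(c1ccccc1)c1ccccc1)([P+](c1ccccc1)(c1ccccc1)c1ccccc1)C2=O.F[B-](F)(F)F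
F5 | step 13 | isobutylshikonin 5,8-bis(tert-butyldimethylsilyl) ether | CC(C)=CC[C@@H](OC(=O)C(C)C)C1=CC(=O)c2c(O[Si](C)(C)C(C)(C)C)ccc(O[Si](C)(C)C(C)(C)C)c2C1=O
F6 | step 10 | 4-methylpent-3-enal | CC(C)=CCC=O
F7 | step 10 | racemic 6-methylhept-5-en-1-yn-3-ol | CC(C)=CCC(O)C#C
F8 | step 10 | 6-methylhept-5-en-1-yn-3-one | CC(C)=CCC(=O)C#C
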